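**Retrosynthetic overview**
1. The dienone is made last, by dearomatizing C5–OMe bond formation on the 5-allyl-6-hydroxy-2,3-dihydrobenzofuran (sets C5).
2. The C5 allyl group comes from the 6-O-allyl ether by aromatic Claisen rearrangement, so the phenol protecting group is reused as the C-allyl group.
3. Dihydrofuran ring B is closed at C3–C3a by 5-exo aryl-radical cyclization of an o-bromophenyl 1-arylallyl ether (sets C3 trans to C2).
4. That ether comes from O1–C2 bond formation by iridium-catalysed asymmetric allylic etherification of a bromophenol with a cinnamyl carbonate (sets C2).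
5. Ring order: aromatic ring A is bought (4-bromoresorcinol), ring B is closed next, ring A is dearomatized at the end.

Assumption: the target SMILES is read as (2S,3S,5R), with 2-aryl and 3-methyl trans and the 5-OMe on the face of the 3-methyl group; the ligand antipode in step 3 and the catalyst antipode in step 6 are assigned by analogy (step 6 is untested) and would be swapped for their mirror images if the observed sense is opposite; (E)-3,4,5-trimethoxycinnamyl alcohol is bought as a catalog compound.

**Route**

Step 1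
Reactants: 1 4-bromoresorcinol (4-bromobenzene-1,3-diol)
Product: 4 5-(allyloxy)-2-bromophenol, via disodium 4-bromobenzene-1,3-diolate 2 (not isolated), via sodium 5-(allyloxy)-2-bromophenolate 3 (not isolated)
Conditions: NaH (2.2 equiv), DMF, 0 °C; allyl bromide (1.0 equiv), −20 °C → rt; 1 M HCl
Reagents that add atoms: allyl bromide, C=CCBr
Why: Williamson etherification of the dianion, in which the phenoxide para to bromine is the more basic and less hindered oxygen and is alkylated first, leaving the OH next to bromine free for step 3 (minor regioisomer and bis-ether removed by chromatography).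

Step 2
Reactants: 5 (E)-3-(3,4,5-trimethoxyphenyl)prop-2-en-1-ol
Product: 6 methyl (E)-3-(3,4,5-trimethoxyphenyl)prop-2-en-1-yl carbonate
Conditions: ClCO2Me (1.2 equiv), pyridine (1.5 equiv), CH2Cl2, 0 °C
Reagents that add atoms: methyl chloroformate, COC(=O)Cl
Why: Standard carbonate formation (O-acylation) of a primary allylic alcohol, which leaves the E-alkene untouched.

Step 3
Reactants: 4 5-(allyloxy)-2-bromophenol; 6 methyl (E)-3-(3,4,5-trimethoxyphenyl)prop-2-en-1-yl carbonate
Product: 8 4-(allyloxy)-1-bromo-2-{[(1S)-1-(3,4,5-trimethoxyphenyl)prop-2-en-1-yl]oxy}benzene, via lithium 5-(allyloxy)-2-bromophenolate 7 (not isolated)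
Conditions: LiN(SiMe3)2 (1.0 equiv), THF, 0 °C; then 6, [Ir(cod)Cl]2 (2 mol %), (Sa,Sc,Sc)-O,O′-(1,1′-binaphthyl-2,2′-diyl) N,N-bis(1-phenylethyl)phosphoramidite (4 mol %), THF, 25 → 40 °C; aq NH4Cl
Reagents that add atoms: none
Why: Iridium-catalysed asymmetric allylic etherification, in which the cyclometalated iridium–phosphoramidite complex ionizes the linear carbonate and the aryloxide attacks the aryl-bearing allyl terminus to give the branched ether, so the future C2 stereocentre is set as S under ligand control while the aryl bromide and the aryl allyl ether stay inert.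

Step 4
Reactants: 8 4-(allyloxy)-1-bromo-2-{[(1S)-1-(3,4,5-trimethoxyphenyl)prop-2-en-1-yl]oxy}benzene
Product: 9 (2S,3S)-6-(allyloxy)-3-methyl-2-(3,4,5-trimethoxyphenyl)-2,3-dihydro-1-benzofuran
Conditions: Bu3SnH (1.3 equiv), AIBN (0.1 equiv), PhH (0.03 M), 80 °C
Reagents that add atoms: none
Why: Tin-hydride-mediated 5-exo-trig aryl radical cyclization, in which the aryl radical closes onto the internal vinyl carbon much faster than it is reduced and does so anti to the C2 aryl group (Beckwith–Houk model for a 4-substituted hexenyl radical), setting C3 as S (2,3-trans) without touching C2.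

Step 5
Reactants: 9 (2S,3S)-6-(allyloxy)-3-methyl-2-(3,4,5-trimethoxyphenyl)-2,3-dihydro-1-benzofuran
Product: 11 (2S,3S)-5-allyl-3-methyl-2-(3,4,5-trimethoxyphenyl)-2,3-dihydro-1-benzofuran-6-ol, via 5H-dienone tautomer 10 (not isolated)
Conditions: PhNEt2, 190 °C (sealed tube), 3 h
Reagents that add atoms: none
Why: Aromatic Claisen rearrangement ([3,3]) followed by enolization, expected to favour C5 over C7 because C5 is para to the ring oxygen, less hindered, and favoured by bond fixation in the five-ring-fused arene (as for 3-alkoxyphenyl and 5-indanyl allyl ethers), with no stereocentre involved.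

Step 6
Reactants: 11 (2S,3S)-5-allyl-3-methyl-2-(3,4,5-trimethoxyphenyl)-2,3-dihydro-1-benzofuran-6-ol
Product: 12 (2S,3S,5R)-5-methoxy-3-methyl-5-(prop-2-en-1-yl)-2-(3,4,5-trimethoxyphenyl)-2,3-dihydro-1-benzofuran-6(5H)-one
Conditions: (R,R)-2,2′-[(2-iodo-1,3-phenylene)bis(oxy)]bis(N-mesitylpropanamide) (10 mol %), mCPBA (1.2 equiv), MeOH (20 equiv), CH2Cl2, −20 °C
Reagents that add atoms: methanol, CO
Why: Proposed new method: catalyst-controlled ortho-methoxylative dearomatization of a 2-alkylphenol, in which mCPBA oxidizes the chiral iodoarene to a trivalent-iodine methoxide, phenol 11 exchanges onto iodine, and the iodine-bound methoxide is passed through a five-membered ligand-coupling transition state to the adjacent allyl-bearing carbon C5 (the para carbon C3a is a hindered ring-fusion carbon out of reach of this inner-sphere delivery, and the weakly ionizing solvent suppresses a free phenoxonium pathway), while the lactamide arms block one face so that the C5–OMe bond forms on the Re face (syn to the C3 methyl) to give 5R and the stable vinylogous-ester dienone; the closest known reaction types are chiral-iodoarene/mCPBA dearomative spirolactonization of phenols, asymmetric hydroxylative phenol dearomatization, and achiral PhI(OAc)2/MeOH oxidation of phenols to quinol ethers.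

**Compound list**
1 | 4-bromoresorcinol (4-bromobenzene-1,3-diol) | Oc1ccc(Br)c(O)c1 | starting material
2 | disodium 4-bromobenzene-1,3-diolate | [Na+].[Na+].[O-]c1ccc(Br)c([O-])c1 | intermediate
3 | sodium 5-(allyloxy)-2-bromophenolate | [Na+].[O-]c1cc(OCC=C)ccc1Br | intermediate
4 | 5-(allyloxy)-2-bromophenol | Oc1cc(OCC=C)ccc1Br | intermediate
5 | (E)-3-(3,4,5-trimethoxyphenyl)prop-2-en-1-ol | OC/C=C/c1cc(OC)c(OC)c(OC)c1 | starting material
6 | methyl (E)-3-(3,4,5-trimethoxyphenyl)prop-2-en-1-yl carbonate | COC(=O)OC/C=C/c1cc(OC)c(OC)c(OC)c1 | intermediate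
7 | lithium 5-(allyloxy)-2-bromophenolate | [Li+].[O-]c1cc(OCC=C)ccc1Br | intermediate
8 | 4-(allyloxy)-1-bromo-2-{[(1S)-1-(3,4,5-trimethoxyphenyl)prop-2-en-1-yl]oxy}benzene | C=CCOc1ccc(Br)c(O[C@H](c2cc(OC)c(OC)c(OC)c2)C=C)c1 | intermediate
9 | (2S,3S)-6-(allyloxy)-3-methyl-2-(3,4,5-trimethoxyphenyl)-2,3-dihydro-1-benzofuran | C=CCOc1ccc2c(c1)O[C@H](c1cc(OC)c(OC)c(OC)c1)[C@H]2C | intermediate
10 | (2S,3S)-5-allyl-3-methyl-2-(3,4,5-trimethoxyphenyl)-2,3-dihydro-1-benzofuran-6(5H)-one (both C5 epimers) | C=CCC1C=C2C(=CC1=O)O[C@H](c1cc(OC)c(OC)c(OC)c1)[C@H]2C | intermediate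
11 | (2S,3S)-5-allyl-3-methyl-2-(3,4,5-trimethoxyphenyl)-2,3-dihydro-1-benzofuran-6-ol | C=CCc1cc2c(cc1O)O[C@H](c1cc(OC)c(OC)c(OC)c1)[C@H]2C | intermediate
12 | (2S,3S,5R)-5-methoxy-3-methyl-5-(prop-2-en-1-yl)-2-(3,4,5-trimethoxyphenyl)-2,3-dihydro-1-benzofuran-6(5H)-one | C=CC[C@@]1(OC)C=C2C(=CC1=O)O[C@H](c1cc(OC)c(OC)c(OC)c1)[C@H]2C | target

**Summary**
Total steps: 6. Longest linear sequence: 5 (steps 1, 3, 4, 5, 6, or equally 2, 3, 4, 5, 6).

Three steps most likely to fail:

Step 6 (the new step). Possible failures are methanol attack at the para carbon C3a, transfer of m-chlorobenzoate instead of methoxide, low facial control, or epoxidation of the allyl group. The product must also be kept below about 40 °C, because 5-allyl dienones of this kind undergo Cope shift of the allyl group to C3a on heating. The fallback sets out from 11 and comes back at 12. Hydroxylative phenol dearomatization with stabilized 2-iodoxybenzoic acid (SIBX, THF, rt) delivers oxygen from pentavalent iodine to the alkyl-bearing ortho carbon. It gives the ortho-quinol (2S,3S,5R)-5-hydroxy-3-methyl-5-(prop-2-en-1-yl)-2-(3,4,5-trimethoxyphenyl)-2,3-dihydro-1-benzofuran-6(5H)-one F6 together with its C5 epimer, which is removed by chromatography. Methylation of the tertiary alcohol with MeI/Ag2O (CH2Cl2, rt, dark) then gives 12.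

Step 5. The allyl group may go partly to C7, and the prolonged heating may cost material. The fallback sets out from 9 and comes back at 11. Pd(PPh3)4 (zerovalent palladium, 2 mol %) with morpholine in THF removes the O-allyl group to give (2S,3S)-3-methyl-2-(3,4,5-trimethoxyphenyl)-2,3-dihydro-1-benzofuran-6-ol F4. Iodination of its phenoxide (I2, NaHCO3, THF–water, 0 °C) occurs ortho to the OH and para to the ring oxygen, giving (2S,3S)-5-iodo-3-methyl-2-(3,4,5-trimethoxyphenyl)-2,3-dihydro-1-benzofuran-6-ol F5. Stille coupling with allyltributylstannane (Pd(PPh3)4, DMF, 80 °C) gives 11.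

Step 3. The hindered ortho-bromophenoxide is a fair leaving group, so the branched ether can re-ionize and lose ee or isomerize to the linear ether. The fallback sets out from 5 and 4 and comes back at 8. Sharpless asymmetric epoxidation of 5 (Ti(OiPr)4, L-(+)-diethyl tartrate, t-BuOOH, 4 Å sieves, CH2Cl2, −20 °C) gives [(2S,3S)-3-(3,4,5-trimethoxyphenyl)oxiran-2-yl]methanol F1. I2, PPh3 and imidazole convert it into (2R,3S)-2-(iodomethyl)-3-(3,4,5-trimethoxyphenyl)oxirane F2. Zn dust in refluxing ethanol opens F2 reductively to (R)-1-(3,4,5-trimethoxyphenyl)prop-2-en-1-ol F3. Mitsunobu etherification of F3 with 4 (PPh3, DIAD, toluene, 0 °C) proceeds with inversion to give 8; some SN2′ product or loss of ee is possible at this allylic, benzylic centre.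

**Further compounds**
F1 | step 3 | [(2S,3S)-3-(3,4,5-trimethoxyphenyl)oxiran-2-yl]methanol | OC[C@@H]1O[C@H]1c1cc(OC)c(OC)c(OC)c1
F2 | step 3 | (2R,3S)-2-(iodomethyl)-3-(3,4,5-trimethoxyphenyl)oxirane | IC[C@@H]1O[C@H]1c1cc(OC)c(OC)c(OC)c1
F3 | step 3 | (R)-1-(3,4,5-trimethoxyphenyl)prop-2-en-1-ol | O[C@@H](c1cc(OC)c(OC)c(OC)c1)C=C
F4 | step 5 | (2S,3S)-3-methyl-2-(3,4,5-trimethoxyphenyl)-2,3-dihydro-1-benzofuran-6-ol | Oc1ccc2c(c1)O[C@H](c1cc(OC)c(OC)c(OC)c1)[C@H]2C
F5 | step 5 | (2S,3S)-5-iodo-3-methyl-2-(3,4,5-trimethoxyphenyl)-2,3-dihydro-1-benzofuran-6-ol | Ic1cc2c(cc1O)O[C@H](c1cc(OC)c(OC)c(OC)c1)[C@H]2C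
F6 | step 6 | (2S,3S,5R)-5-hydroxy-3-methyl-5-(prop-2-en-1-yl)-2-(3,4,5-trimethoxyphenyl)-2,3-dihydro-1-benzofuran-6(5H)-one | C=CC[C@@]1(O)C=C2C(=CC1=O)O[C@H](c1cc(OC)c(OC)c(OC)c1)[C@H]2C
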